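Atom labels C1–C26 follow the order of the target SMILES (C1 = exocyclic CH2, C26 = ring-fusion CH bonded to C2).
Retrosynthesis cuts the lactone bond C23–O22 (back to a 1,4-diol), then C14–C15 and C14–C20 (boron chemistry on the C14 carbinol), then the C6–C8 methyl bond and the C5 oxygen, then the ring bonds C9–C26 and C2–C3 together, and finally traces the chain to geraniol.
Enabling feature: the methylene C1=C2 is exocyclic on the seven-membered ring (C2, C3, C4, C5, C6, C9, C26) at the carbon bonded to fusion atom C26, which is shared with the cyclopentane (C9, C10, C11, C12, C26). C26–C2=C1 is what an allene leaves after its inner π bond adds to a vinylcyclopropane (alkene C9=C6, ring C5/C4/C3); a silyloxy group on C5 then emerges as an enol silane that accepts the second C6 methyl.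
Forward: geraniol is epoxidised and rearranged to the quaternary aldehyde (C12) and extended at both ends to the allene–siloxyvinylcyclopropane. One rhodium step then closes cyclopentane and cycloheptene together. C6 methylation, C5 deoxygenation, lithiation–borylation at C14 with a C20 boronate, one-carbon homologation/oxidation, acetylation and oxidative lactonisation finish the molecule.
Stereochemistry: C12 comes from Sharpless epoxidation plus a stereospecific siloxymethyl shift; C9 and C26 from C12 in the cycloaddition (cis fusion); C14 from (+)-sparteine-directed lithiation; C20 from a ligand-controlled copper borylation, transferred with retention.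

Key step: step 10

Assumption: the Josiphos antipode named in step 18 is taken to be the one that gives the (S)-boronate 24; if it favours the (R)-enantiomer, the mirror-image ligand is used.

Bicyclic compounds are named with azulene locants 1 = C12, 2 = C11, 3 = C10, 3a = C9, 4 = C6, 5 = C5, 6 = C4, 7 = C3, 8 = C2, 8a = C26.

Step 1
Reactants: 1 geraniol
Product: 2 [(2S,3S)-3-methyl-3-(4-methylpent-3-en-1-yl)oxiran-2-yl]methanol
Conditions: Ti(OiPr)4 (5 mol%), L-(+)-diethyl tartrate (7 mol%), tBuOOH, 4 Å MS, CH2Cl2, −20 °C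
Reagents that add atoms: tert-butyl hydroperoxide, CC(C)(C)OO
Why: Sharpless asymmetric epoxidation of the allylic alcohol with the L-(+)-tartrate catalyst delivers oxygen to the face that gives the (2S,3S)-epoxide and leaves the remote trisubstituted alkene untouched.

Step 2
Reactants: 2 (2S,3S)-epoxygeraniol
Product: 3 {[(2S,3S)-3-methyl-3-(4-methylpent-3-en-1-yl)oxiran-2-yl]methoxy}tri(propan-2-yl)silane
Conditions: TIPSCl, imidazole, DMF, rt
Reagents that add atoms: chlorotri(propan-2-yl)silane, CC(C)[Si](Cl)(C(C)C)C(C)C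
Why: Standard silylation of the primary alcohol; the bulky silyl ether is needed for the siloxymethyl shift of step 3 and later serves as the larger arm on C12.

Step 3
Reactants: 3 epoxy silyl ether
Product: 4 (2S)-2,6-dimethyl-2-{[tri(propan-2-yl)silyloxy]methyl}hept-5-enal
Conditions: MABR [methylaluminium bis(4-bromo-2,6-di-tert-butylphenoxide), 2 equiv, preformed], CH2Cl2, −78 → −20 °C
Reagents that add atoms: none
Why: The bulky aluminium Lewis acid opens the epoxide at its tertiary carbon and the siloxymethyl group shifts anti to the departing oxygen (epoxy silyl ether to β-siloxy aldehyde rearrangement, a semipinacol-type 1,2-shift), so the epoxide chirality is transferred with inversion at the migration terminus to the quaternary centre that becomes C12.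

Step 4
Reactants: 4 quaternary aldehyde
Product: 5 (3R)-3,7-dimethyl-3-{[tri(propan-2-yl)silyloxy]methyl}oct-6-en-1-yne
Conditions: dimethyl (1-diazo-2-oxopropyl)phosphonate, K2CO3, MeOH, 0 °C → rt
Reagents that add atoms: dimethyl (1-diazo-2-oxopropyl)phosphonate, COP(=O)(OC)C(=[N+]=[N-])C(C)=O
Why: Ohira–Bestmann (Seyferth–Gilbert) homologation converts the non-enolisable aldehyde into the terminal alkyne under carbonate conditions that can neither epimerise the quaternary centre nor cleave the silyl ether.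

Step 5
Reactants: 5 enyne
Product: 7 (4R)-4-methyl-4-{[tri(propan-2-yl)silyloxy]methyl}hex-5-ynal, via vicinal diol 6 (not isolated)
Conditions: OsO4 (2 mol%), NaIO4, 2,6-lutidine, dioxane/H2O, rt
Reagents that add atoms: osmium tetroxide, O=[Os](=O)(=O)=O; sodium periodate, [Na+].[O-][I](=O)(=O)=O; water, O
Why: Lemieux–Johnson oxidation: osmium dihydroxylates the electron-rich trisubstituted alkene far faster than the terminal alkyne and periodate cleaves the diol to the aldehyde and acetone.

Step 6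
Reactants: 7 alkynyl aldehyde
Product: 8 (3E,7R)-3,7-dimethyl-7-{[tri(propan-2-yl)silyloxy]methyl}non-3-en-8-yn-2-one
Conditions: Ph3P=C(Me)COMe, toluene, 100 °C
Reagents that add atoms: 3-(triphenylphosphoranylidene)butan-2-one, CC(=O)C(C)=P(c1ccccc1)(c1ccccc1)c1ccccc1
Why: Wittig olefination with the acyl-stabilised α-methyl ylide should give the trisubstituted enone with the chain trans to the acyl group (E), the geometry the vinylcyclopropane needs.

Step 7
Reactants: 8 enone
Product: 9 triethyl{[(3E,7R)-3,7-dimethyl-7-{[tri(propan-2-yl)silyloxy]methyl}nona-1,3-dien-8-yn-2-yl]oxy}silane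
Conditions: TESOTf, Et3N, CH2Cl2, −78 → 0 °C
Reagents that add atoms: triethylsilyl trifluoromethanesulfonate, CC[Si](CC)(CC)OS(=O)(=O)C(F)(F)F
Why: Silyl triflate/amine enol silylation of the methyl ketone gives the cross-conjugated 2-silyloxydiene because the methyl group is the only α-position that can be deprotonated.

Step 8
Reactants: 9 2-silyloxydiene
Product: 10 triethyl({1-[(2E,6R)-6-methyl-6-{[tri(propan-2-yl)silyloxy]methyl}oct-2-en-7-yn-2-yl]cyclopropyl}oxy)silane
Conditions: Et2Zn, CH2I2, CH2Cl2, 0 °C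
Reagents that add atoms: diiodomethane, ICI
Why: The zinc carbenoid (Furukawa variant of the Simmons–Smith cyclopropanation) adds to the electron-rich enol-ether double bond in preference to the trisubstituted alkene and the alkyne, giving the 1-silyloxy-1-alkenylcyclopropane.

Step 9
Reactants: 10 siloxyvinylcyclopropane alkyne
Product: 12 triethyl({1-[(2E,6R)-6-methyl-6-{[tri(propan-2-yl)silyloxy]methyl}nona-2,7,8-trien-2-yl]cyclopropyl}oxy)silane, via propargylic amine 11 (not isolated)
Conditions: (CH2O)n, CuI (0.5 equiv), Cy2NH, dioxane, 100 °C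
Reagents that add atoms: formaldehyde (as paraformaldehyde), C=O
Why: Crabbé homologation: copper-mediated Mannich coupling to the propargylic amine followed by intramolecular hydride transfer and loss of the imine turns the terminal alkyne into the monosubstituted allene without touching the quaternary centre or the silyl ethers.

Step 10
Reactants: 12 allene–siloxyvinylcyclopropane
Product: 13 triethyl{[(1R,3aR,8aS)-1,4-dimethyl-8-methylidene-1-{[tri(propan-2-yl)silyloxy]methyl}-1,2,3,3a,6,7,8,8a-octahydroazulen-5-yl]oxy}silane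
Conditions: [Rh(CO)2Cl]2 (2.5 mol%), toluene (0.02 M), 90 °C; filtration through basic alumina, used crude
Reagents that add atoms: none
Why: Rhodium(I) coordinates the vinylcyclopropane, cleaves the C3–C5 bond with release of strain to a π-allyl/σ-alkyl rhodacycle, inserts the inner allene π bond (C26=C2) and reductively eliminates C2–C3; the closest known reaction type is the rhodium-catalysed intramolecular [5+2] cycloaddition of allenes with vinylcyclopropanes. The cyclopentane closes when the three-atom tether (C12–C11–C10) brings C26 onto C9 in the migratory insertion, and the cycloheptene closes by C(sp2)–C(sp3) reductive elimination from the eight-membered rhodacycle, leaving the outer allene bond as the exocyclic methylene and the C5 oxygen as the C5=C6 enol silane. C9 and C26 form cis because both bonds are made suprafacially within a cis-fused bicyclic metallacycle, the E alkene placing H-9 on the side of H-26. Their absolute sense is set by quaternary C12, whose larger silyloxymethyl arm turns away from the C26–C2 bond and the metal so that C2 ends syn to the C12 methyl. The step needs selectivity for the inner allene bond and for cleavage of the cyclopropane towards C3, both secured by the tether length and by the C5 silyloxy group, which accelerates and directs the ring opening.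

Step 11
Reactants: 13 enol silane
Product: 15 (1R,3aR,8aS)-1,4,4-trimethyl-8-methylidene-1-{[tri(propan-2-yl)silyloxy]methyl}octahydroazulen-5(1H)-one, via lithium enolate 14 (not isolated)
Conditions: MeLi, THF, 0 °C → rt; then MeI, DMPU, −78 → 0 °C
Reagents that add atoms: iodomethane, CI
Why: Methyllithium cleaves the triethylsilyl enol ether to the regiodefined tetrasubstituted lithium enolate, which is C-methylated at C6 (regiospecific enolate alkylation) to complete the gem-dimethyl group; C6 is then no longer stereogenic and C9 is not enolisable.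

Step 12
Reactants: 15 ketone
Product: 16 (1R,3aR,8aS)-1,4,4-trimethyl-8-methylidene-1-{[tri(propan-2-yl)silyloxy]methyl}decahydroazulen-5-ol (C5 epimers)
Conditions: LiAlH4, Et2O, 0 °C
Reagents that add atoms: none
Why: Hydride reduction of the hindered ketone; either carbinol epimer serves because C5 is deoxygenated in step 14.

Step 13
Reactants: 16 alcohol
Product: 18 O-[(1R,3aR,8aS)-1,4,4-trimethyl-8-methylidene-1-{[tri(propan-2-yl)silyloxy]methyl}decahydroazulen-5-yl] S-methyl carbonodithioate, via sodium xanthate 17 (not isolated)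
Conditions: NaH, imidazole (cat.), THF, 0 °C → reflux; CS2; then MeI, rt
Reagents that add atoms: carbon disulfide, S=C=S; iodomethane, CI
Why: Addition of the alkoxide to carbon disulfide and S-methylation gives the xanthate needed for radical deoxygenation.

Step 14
Reactants: 18 xanthate
Product: 19 {[(1R,3aR,8aS)-1,4,4-trimethyl-8-methylidenedecahydroazulen-1-yl]methoxy}tri(propan-2-yl)silane
Conditions: Bu3SnH, AIBN (cat.), toluene, 110 °C
Reagents that add atoms: none
Why: Barton–McCombie deoxygenation: stannyl radical adds to the thiocarbonyl, β-scission gives the secondary C5 radical and the stannane transfers hydrogen, the radical having only disfavoured 4-exo or 5-endo paths to the exocyclic alkene.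

Step 15
Reactants: 19 silyl ether
Product: 20 [(1R,3aR,8aS)-1,4,4-trimethyl-8-methylidenedecahydroazulen-1-yl]methanol
Conditions: TBAF, THF, rt → 50 °C
Reagents that add atoms: none
Why: Fluoride cleaves the neopentyl triisopropylsilyl ether; nothing else in the hydrocarbon is affected.

Step 16
Reactants: 20 neopentyl alcohol
Product: 21 [(1R,3aR,8aS)-1,4,4-trimethyl-8-methylidenedecahydroazulen-1-yl]methyl 2,4,6-tri(propan-2-yl)benzoate
Conditions: NaH, 2,4,6-triisopropylbenzoyl chloride, THF, 0 → 60 °C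
Reagents that add atoms: 2,4,6-tri(propan-2-yl)benzoyl chloride, CC(C)c1cc(C(C)C)c(C(Cl)=O)c(C(C)C)c1
Why: O-acylation of the sodium alkoxide gives the hindered benzoate that directs α-lithiation at C14, resists attack at its carbonyl and is a good leaving group for the later 1,2-shift.

Step 17
Reactants: 22 2-[(tert-butyldimethylsilyl)oxy]acetaldehyde
Product: 23 ethyl (2E)-4-[(tert-butyldimethylsilyl)oxy]but-2-enoate
Conditions: Ph3P=CHCO2Et, CH2Cl2, rt
Reagents that add atoms: ethyl (triphenylphosphoranylidene)acetate, CCOC(=O)C=P(c1ccccc1)(c1ccccc1)c1ccccc1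
Why: Wittig olefination with the ester-stabilised ylide gives the E enoate.

Step 18
Reactants: 23 enoate
Product: 24 ethyl (3S)-4-[(tert-butyldimethylsilyl)oxy]-3-(4,4,5,5-tetramethyl-1,3,2-dioxaborolan-2-yl)butanoate
Conditions: B2pin2, CuCl (3 mol%), NaOtBu (5 mol%), (R,SFp)-Josiphos (3 mol%), MeOH (2 equiv), THF, rt
Reagents that add atoms: bis(pinacolato)diboron, CC1(C)OB(OC1(C)C)B1OC(C)(C)C(C)(C)O1
Why: Copper(I)–boryl conjugate addition to the enoate under chiral bisphosphine control followed by protonation of the copper enolate (asymmetric β-borylation) sets the stereocentre that becomes C20.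

Step 19
Reactants: 24 β-boryl ester
Product: 25 (3S)-4-[(tert-butyldimethylsilyl)oxy]-3-(4,4,5,5-tetramethyl-1,3,2-dioxaborolan-2-yl)butan-1-ol
Conditions: DIBAL-H, CH2Cl2, −78 → 0 °C; Rochelle salt
Reagents that add atoms: none
Why: Hydride reduction of the ester to the primary alcohol at low temperature, which the pinacol boronate should tolerate.

Step 20
Reactants: 25 boryl alcohol
Product: 26 2-[(2S)-1,4-bis{[tert-butyl(dimethyl)silyl]oxy}butan-2-yl]-4,4,5,5-tetramethyl-1,3,2-dioxaborolane
Conditions: TBSCl, imidazole, DMF, rt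
Reagents that add atoms: tert-butylchlorodimethylsilane, CC(C)(C)[Si](C)(C)Cl
Why: Standard silylation gives the bis-silyl ether, so the boronate carries no acidic or electrophilic group into the organolithium step.

Step 21
Reactants: 21 benzoate; 26 secondary boronic ester
Product: 29 2-{(1R,2R)-4-[(tert-butyldimethylsilyl)oxy]-2-{[(tert-butyldimethylsilyl)oxy]methyl}-1-[(1S,3aR,8aS)-1,4,4-trimethyl-8-methylidenedecahydroazulen-1-yl]butyl}-4,4,5,5-tetramethyl-1,3,2-dioxaborolane, via lithiated benzoate 27 (not isolated), via boronate complex 28 (not isolated)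
Conditions: sBuLi, (+)-sparteine, Et2O, −78 °C, 5 h; then 26, −78 °C, 2 h; then MgBr2·OEt2, 35 °C, 16 h
Reagents that add atoms: none
Why: Lithiation–borylation: sBuLi/(+)-sparteine removes the pro-R hydrogen next to the benzoate oxygen, the configurationally stable carbenoid adds to boron with retention, and the secondary alkyl group then shifts from boron to carbon with inversion at C14 and retention at C20 as the benzoate leaves, so both side-chain stereocentres are reagent-derived.

Step 22
Reactants: 29 secondary boronic ester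
Product: 32 (2R,3R)-5-[(tert-butyldimethylsilyl)oxy]-3-{[(tert-butyldimethylsilyl)oxy]methyl}-2-[(1R,3aR,8aS)-1,4,4-trimethyl-8-methylidenedecahydroazulen-1-yl]pentan-1-ol, via chloromethyl boronate complex 30 (not isolated), via homologated boronic ester 31 (not isolated)
Conditions: BrCH2Cl, nBuLi, THF, −78 °C → rt; then 2 M NaOH, 30% H2O2, THF, 0 °C → rt
Reagents that add atoms: bromochloromethane, ClCBr; hydrogen peroxide, OO
Why: Matteson homologation: chloromethyllithium adds to boron and C14 migrates to the CH2 group with retention as chloride leaves, after which the primary boronate is oxidised with retention to the C15 alcohol while silyl ethers and the alkene survive basic peroxide.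

Step 23
Reactants: 32 primary alcohol
Product: 33 (2R,3R)-5-[(tert-butyldimethylsilyl)oxy]-3-{[(tert-butyldimethylsilyl)oxy]methyl}-2-[(1R,3aR,8aS)-1,4,4-trimethyl-8-methylidenedecahydroazulen-1-yl]pentyl acetate
Conditions: Ac2O, pyridine, DMAP (cat.), CH2Cl2, rt
Reagents that add atoms: acetic anhydride, CC(=O)OC(C)=O
Why: Acetylation of the only free hydroxyl fixes the C15 acetate before the other two oxygens are released.

Step 24
Reactants: 33 bis-silyl ether acetate
Product: 34 (2R,3R)-5-hydroxy-3-(hydroxymethyl)-2-[(1R,3aR,8aS)-1,4,4-trimethyl-8-methylidenedecahydroazulen-1-yl]pentyl acetate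
Conditions: HF·pyridine, THF/pyridine, 0 °C → rt
Reagents that add atoms: none
Why: Buffered fluoride removes both primary silyl ethers without hydrolysing the acetate or isomerising the exocyclic alkene.

Step 25
Reactants: 34 diol acetate
Product: 36 (2R)-2-[(3R)-5-oxooxolan-3-yl]-2-[(1R,3aR,8aS)-1,4,4-trimethyl-8-methylidenedecahydroazulen-1-yl]ethyl acetate, via lactol 35 (not isolated)
Conditions: TEMPO (20 mol%), PhI(OAc)2 (3 equiv), CH2Cl2, rt
Reagents that add atoms: none
Why: Oxidative lactonisation of the 1,4-diol: the oxoammonium oxidant takes the less hindered C23 alcohol to the aldehyde, the C21 hydroxyl closes the lactol and a second oxidation gives the γ-lactone with its carbonyl at C23.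

Compound list
1 | geraniol, (2E)-3,7-dimethylocta-2,6-dien-1-ol | CC(C)=CCC/C(C)=C/CO | starting material
2 | [(2S,3S)-3-methyl-3-(4-methylpent-3-en-1-yl)oxiran-2-yl]methanol | OC[C@@H]1O[C@@]1(C)CCC=C(C)C | intermediate
3 | {[(2S,3S)-3-methyl-3-(4-methylpent-3-en-1-yl)oxiran-2-yl]methoxy}tri(propan-2-yl)silane | CC(C)[Si](OC[C@@H]1O[C@@]1(C)CCC=C(C)C)(C(C)C)C(C)C | intermediate
4 | (2S)-2,6-dimethyl-2-{[tri(propan-2-yl)silyloxy]methyl}hept-5-enal | O=C[C@](C)(CO[Si](C(C)C)(C(C)C)C(C)C)CCC=C(C)C | intermediate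
5 | (3R)-3,7-dimethyl-3-{[tri(propan-2-yl)silyloxy]methyl}oct-6-en-1-yne | C#C[C@](C)(CO[Si](C(C)C)(C(C)C)C(C)C)CCC=C(C)C | intermediate
6 | (6R)-2,6-dimethyl-6-{[tri(propan-2-yl)silyloxy]methyl}oct-7-yne-2,3-diol (C3 epimers) | C#C[C@](C)(CO[Si](C(C)C)(C(C)C)C(C)C)CCC(O)C(C)(C)O | intermediate
7 | (4R)-4-methyl-4-{[tri(propan-2-yl)silyloxy]methyl}hex-5-ynal | C#C[C@](C)(CO[Si](C(C)C)(C(C)C)C(C)C)CCC=O | intermediate
8 | (3E,7R)-3,7-dimethyl-7-{[tri(propan-2-yl)silyloxy]methyl}non-3-en-8-yn-2-one | CC(=O)/C(C)=C/CC[C@@](C)(CO[Si](C(C)C)(C(C)C)C(C)C)C#C | intermediate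
9 | triethyl{[(3E,7R)-3,7-dimethyl-7-{[tri(propan-2-yl)silyloxy]methyl}nona-1,3-dien-8-yn-2-yl]oxy}silane | C=C(O[Si](CC)(CC)CC)/C(C)=C/CC[C@@](C)(CO[Si](C(C)C)(C(C)C)C(C)C)C#C | intermediate
10 | triethyl({1-[(2E,6R)-6-methyl-6-{[tri(propan-2-yl)silyloxy]methyl}oct-2-en-7-yn-2-yl]cyclopropyl}oxy)silane | CC[Si](CC)(CC)OC1(CC1)/C(C)=C/CC[C@@](C)(CO[Si](C(C)C)(C(C)C)C(C)C)C#C | intermediate
11 | Mannich base of 10, the alkyne terminus carrying CH2N(cyclohexyl)2 | CC[Si](CC)(CC)OC1(CC1)/C(C)=C/CC[C@@](C)(CO[Si](C(C)C)(C(C)C)C(C)C)C#CCN(C1CCCCC1)C1CCCCC1 | intermediate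
12 | triethyl({1-[(2E,6R)-6-methyl-6-{[tri(propan-2-yl)silyloxy]methyl}nona-2,7,8-trien-2-yl]cyclopropyl}oxy)silane | C=C=C[C@](C)(CO[Si](C(C)C)(C(C)C)C(C)C)CC/C=C(\C)C1(O[Si](CC)(CC)CC)CC1 | intermediate
13 | triethyl{[(1R,3aR,8aS)-1,4-dimethyl-8-methylidene-1-{[tri(propan-2-yl)silyloxy]methyl}-1,2,3,3a,6,7,8,8a-octahydroazulen-5-yl]oxy}silane (cis-fused) | C=C1CCC(O[Si](CC)(CC)CC)=C(C)[C@@H]2CC[C@@](C)(CO[Si](C(C)C)(C(C)C)C(C)C)[C@H]12 | intermediate
14 | lithium (1R,3aR,8aS)-1,4-dimethyl-8-methylidene-1-{[tri(propan-2-yl)silyloxy]methyl}-1,2,3,3a,6,7,8,8a-octahydroazulen-5-olate | C=C1CCC(O[Li])=C(C)[C@@H]2CC[C@@](C)(CO[Si](C(C)C)(C(C)C)C(C)C)[C@H]12 | intermediate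
15 | (1R,3aR,8aS)-1,4,4-trimethyl-8-methylidene-1-{[tri(propan-2-yl)silyloxy]methyl}octahydroazulen-5(1H)-one | C=C1CCC(=O)C(C)(C)[C@@H]2CC[C@@](C)(CO[Si](C(C)C)(C(C)C)C(C)C)[C@H]12 | intermediate
16 | (1R,3aR,8aS)-1,4,4-trimethyl-8-methylidene-1-{[tri(propan-2-yl)silyloxy]methyl}decahydroazulen-5-ol (C5 epimers) | C=C1CCC(O)C(C)(C)[C@@H]2CC[C@@](C)(CO[Si](C(C)C)(C(C)C)C(C)C)[C@H]12 | intermediate
17 | sodium O-[(1R,3aR,8aS)-1,4,4-trimethyl-8-methylidene-1-{[tri(propan-2-yl)silyloxy]methyl}decahydroazulen-5-yl] carbonodithioate (C5 epimers) | C=C1CCC(OC(=S)[S-])C(C)(C)[C@@H]2CC[C@@](C)(CO[Si](C(C)C)(C(C)C)C(C)C)[C@H]12.[Na+] | intermediate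
18 | O-[(1R,3aR,8aS)-1,4,4-trimethyl-8-methylidene-1-{[tri(propan-2-yl)silyloxy]methyl}decahydroazulen-5-yl] S-methyl carbonodithioate (C5 epimers) | C=C1CCC(OC(=S)SC)C(C)(C)[C@@H]2CC[C@@](C)(CO[Si](C(C)C)(C(C)C)C(C)C)[C@H]12 | intermediate
19 | {[(1R,3aR,8aS)-1,4,4-trimethyl-8-methylidenedecahydroazulen-1-yl]methoxy}tri(propan-2-yl)silane | C=C1CCCC(C)(C)[C@@H]2CC[C@@](C)(CO[Si](C(C)C)(C(C)C)C(C)C)[C@H]12 | intermediate
20 | [(1R,3aR,8aS)-1,4,4-trimethyl-8-methylidenedecahydroazulen-1-yl]methanol | C=C1CCCC(C)(C)[C@@H]2CC[C@@](C)(CO)[C@H]12 | intermediate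
21 | [(1R,3aR,8aS)-1,4,4-trimethyl-8-methylidenedecahydroazulen-1-yl]methyl 2,4,6-tri(propan-2-yl)benzoate | C=C1CCCC(C)(C)[C@@H]2CC[C@@](C)(COC(=O)c3c(C(C)C)cc(C(C)C)cc3C(C)C)[C@H]12 | intermediate
22 | 2-[(tert-butyldimethylsilyl)oxy]acetaldehyde | CC(C)(C)[Si](C)(C)OCC=O | starting material
23 | ethyl (2E)-4-[(tert-butyldimethylsilyl)oxy]but-2-enoate | CCOC(=O)/C=C/CO[Si](C)(C)C(C)(C)C | intermediate
24 | ethyl (3S)-4-[(tert-butyldimethylsilyl)oxy]-3-(4,4,5,5-tetramethyl-1,3,2-dioxaborolan-2-yl)butanoate | CCOC(=O)C[C@H](B1OC(C)(C)C(C)(C)O1)CO[Si](C)(C)C(C)(C)C | intermediate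
25 | (3S)-4-[(tert-butyldimethylsilyl)oxy]-3-(4,4,5,5-tetramethyl-1,3,2-dioxaborolan-2-yl)butan-1-ol | OCC[C@H](B1OC(C)(C)C(C)(C)O1)CO[Si](C)(C)C(C)(C)C | intermediate
26 | 2-[(2S)-1,4-bis{[tert-butyl(dimethyl)silyl]oxy}butan-2-yl]-4,4,5,5-tetramethyl-1,3,2-dioxaborolane | CC(C)(C)[Si](C)(C)OCC[C@H](B1OC(C)(C)C(C)(C)O1)CO[Si](C)(C)C(C)(C)C | intermediate
27 | (R)-lithio[(1R,3aR,8aS)-1,4,4-trimethyl-8-methylidenedecahydroazulen-1-yl]methyl 2,4,6-tri(propan-2-yl)benzoate, sparteine-complexed | C=C1CCCC(C)(C)[C@@H]2CC[C@@](C)([C@@H]([Li])OC(=O)c3c(C(C)C)cc(C(C)C)cc3C(C)C)[C@H]12 | intermediate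
28 | lithium boronate complex of 27 and 26 (boron bonded to C14 and C20, benzoate still on C14) | C=C1CCCC(C)(C)[C@@H]2CC[C@@](C)([C@@H]([B-]3(OC(C)(C)C(C)(C)O3)[C@@H](CCO[Si](C)(C)C(C)(C)C)CO[Si](C)(C)C(C)(C)C)OC(=O)c3c(C(C)C)cc(C(C)C)cc3C(C)C)[C@H]12.[Li+] | intermediate
29 | 2-{(1R,2R)-4-[(tert-butyldimethylsilyl)oxy]-2-{[(tert-butyldimethylsilyl)oxy]methyl}-1-[(1S,3aR,8aS)-1,4,4-trimethyl-8-methylidenedecahydroazulen-1-yl]butyl}-4,4,5,5-tetramethyl-1,3,2-dioxaborolane (the 1S locant reflects a priority change only) | C=C1CCCC(C)(C)[C@@H]2CC[C@@](C)([C@H](B3OC(C)(C)C(C)(C)O3)[C@@H](CCO[Si](C)(C)C(C)(C)C)CO[Si](C)(C)C(C)(C)C)[C@H]12 | intermediate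
30 | lithium chloromethyl boronate complex of 29 | C=C1CCCC(C)(C)[C@@H]2CC[C@@](C)([C@H]([B-]3(CCl)OC(C)(C)C(C)(C)O3)[C@@H](CCO[Si](C)(C)C(C)(C)C)CO[Si](C)(C)C(C)(C)C)[C@H]12.[Li+] | intermediate
31 | 2-{(2R,3R)-5-[(tert-butyldimethylsilyl)oxy]-3-{[(tert-butyldimethylsilyl)oxy]methyl}-2-[(1S,3aR,8aS)-1,4,4-trimethyl-8-methylidenedecahydroazulen-1-yl]pentyl}-4,4,5,5-tetramethyl-1,3,2-dioxaborolane | C=C1CCCC(C)(C)[C@@H]2CC[C@@](C)([C@H](CB3OC(C)(C)C(C)(C)O3)[C@@H](CCO[Si](C)(C)C(C)(C)C)CO[Si](C)(C)C(C)(C)C)[C@H]12 | intermediate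
32 | (2R,3R)-5-[(tert-butyldimethylsilyl)oxy]-3-{[(tert-butyldimethylsilyl)oxy]methyl}-2-[(1R,3aR,8aS)-1,4,4-trimethyl-8-methylidenedecahydroazulen-1-yl]pentan-1-ol | C=C1CCCC(C)(C)[C@@H]2CC[C@@](C)([C@H](CO)[C@@H](CCO[Si](C)(C)C(C)(C)C)CO[Si](C)(C)C(C)(C)C)[C@H]12 | intermediate
33 | (2R,3R)-5-[(tert-butyldimethylsilyl)oxy]-3-{[(tert-butyldimethylsilyl)oxy]methyl}-2-[(1R,3aR,8aS)-1,4,4-trimethyl-8-methylidenedecahydroazulen-1-yl]pentyl acetate | C=C1CCCC(C)(C)[C@@H]2CC[C@@](C)([C@H](COC(C)=O)[C@@H](CCO[Si](C)(C)C(C)(C)C)CO[Si](C)(C)C(C)(C)C)[C@H]12 | intermediate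
34 | (2R,3R)-5-hydroxy-3-(hydroxymethyl)-2-[(1R,3aR,8aS)-1,4,4-trimethyl-8-methylidenedecahydroazulen-1-yl]pentyl acetate | C=C1CCCC(C)(C)[C@@H]2CC[C@@](C)([C@H](COC(C)=O)[C@@H](CCO)CO)[C@H]12 | intermediate
35 | (2R)-2-[(3R)-5-hydroxyoxolan-3-yl]-2-[(1R,3aR,8aS)-1,4,4-trimethyl-8-methylidenedecahydroazulen-1-yl]ethyl acetate (lactol epimers) | C=C1CCCC(C)(C)[C@@H]2CC[C@@](C)([C@H](COC(C)=O)[C@@H]3COC(O)C3)[C@H]12 | intermediate
36 | (2R)-2-[(3R)-5-oxooxolan-3-yl]-2-[(1R,3aR,8aS)-1,4,4-trimethyl-8-methylidenedecahydroazulen-1-yl]ethyl acetate (CNP0235949.1) | C=C1CCCC(C)(C)[C@@H]2CC[C@@](C)([C@H](COC(C)=O)[C@@H]3COC(=O)C3)[C@H]12 | target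

Total step count: 25. Longest linear sequence: 21 steps (steps 1–16 and 21–25, from geraniol); steps 17–20 form the four-step branch to boronate 26.

Steps most likely to fail

Step 10. The rhodium may be slow to open and insert a vinylcyclopropane that carries both the C6 methyl and the C5 silyloxy group, so that allene oligomerisation or loss of the enol silane overtakes the cycloaddition. The fallback sets out from 7 and returns at 13. The Wittig reaction is run with 1-(triphenylphosphoranylidene)propan-2-one to give the disubstituted enone F1. Silylation, cyclopropanation and Crabbé homologation as in steps 7–9 give the silyloxydiene F2, the siloxyvinylcyclopropane alkyne F3 and the allene F4, which lacks the alkene methyl and belongs to the substrate class on which this cycloaddition is established. Its cycloadduct, the enol silane F5, is methylated once at C6 (MeLi, then MeI) to the monomethyl ketone F6. Equilibrating silylation (Et3SiCl, NaI, Et3N, MeCN) to the more substituted enol silane then gives 13.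

Step 21. Formation of the boronate between two congested partners, or its 1,2-shift, may stall, so that decomposition of the carbenoid or β-elimination of silanolate from the boronate takes over. The fallback sets out from 21 and returns at 36. The same lithiated benzoate 27 is trapped with furan-3-ylboronic acid pinacol ester, a flat partner without a β-leaving group, to give the furyl boronic ester F7. Matteson homologation gives the primary boronic ester F8, oxidation gives the alcohol F9, and acetylation gives the acetate F10. Dye-sensitised photooxygenation with iPr2NEt at −78 °C converts the 3-alkylfuran into the γ-hydroxybutenolide F11, and NaBH4 reduces this to the butenolide F12. Copper hydride conjugate reduction under p-tol-BINAP control (antipode chosen for hydride delivery to the face that gives 20R; Cu(OAc)2, PMHS, tBuOH, toluene) then gives 36.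

Step 11. Proton transfer between the hindered enolate and the product ketone may scramble the enolate and lead to methylation at C4 or over-methylation, and O-methylation may compete. The fallback sets out from 13 and returns at 15. The enol silane is alkylated without a free enolate, using chloromethyl phenyl sulfide and ZnBr2 in CH2Cl2, to give the α-(phenylsulfanylmethyl) ketone F13. Desulfurisation with acetone-deactivated Raney nickel then gives 15.

Further compounds
F1 | step 10 | (3E,7R)-7-methyl-7-{[tri(propan-2-yl)silyloxy]methyl}non-3-en-8-yn-2-one | CC(=O)/C=C/CC[C@@](C)(CO[Si](C(C)C)(C(C)C)C(C)C)C#C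
F2 | step 10 | triethyl{[(3E,7R)-7-methyl-7-{[tri(propan-2-yl)silyloxy]methyl}nona-1,3-dien-8-yn-2-yl]oxy}silane | C=C(O[Si](CC)(CC)CC)/C=C/CC[C@@](C)(CO[Si](C(C)C)(C(C)C)C(C)C)C#C
F3 | step 10 | triethyl({1-[(1E,5R)-5-methyl-5-{[tri(propan-2-yl)silyloxy]methyl}hept-1-en-6-yn-1-yl]cyclopropyl}oxy)silane | CC[Si](CC)(CC)OC1(CC1)/C=C/CC[C@@](C)(CO[Si](C(C)C)(C(C)C)C(C)C)C#C
F4 | step 10 | triethyl({1-[(1E,5R)-5-methyl-5-{[tri(propan-2-yl)silyloxy]methyl}octa-1,6,7-trien-1-yl]cyclopropyl}oxy)silane | C=C=C[C@](C)(CO[Si](C(C)C)(C(C)C)C(C)C)CC/C=C/C1(O[Si](CC)(CC)CC)CC1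
F5 | step 10 | triethyl{[(1R,3aR,8aS)-1-methyl-8-methylidene-1-{[tri(propan-2-yl)silyloxy]methyl}-1,2,3,3a,6,7,8,8a-octahydroazulen-5-yl]oxy}silane | C=C1CCC(O[Si](CC)(CC)CC)=C[C@@H]2CC[C@@](C)(CO[Si](C(C)C)(C(C)C)C(C)C)[C@H]12
F6 | step 10 | (1R,3aR,8aS)-1,4-dimethyl-8-methylidene-1-{[tri(propan-2-yl)silyloxy]methyl}octahydroazulen-5(1H)-one (C4 epimers) | C=C1CCC(=O)C(C)[C@@H]2CC[C@@](C)(CO[Si](C(C)C)(C(C)C)C(C)C)[C@H]12
F7 | step 21 | pinacol boronate with boron and furan-3-yl on C14, 2-{furan-3-yl[(1S,3aR,8aS)-1,4,4-trimethyl-8-methylidenedecahydroazulen-1-yl]methyl}-4,4,5,5-tetramethyl-1,3,2-dioxaborolane | C=C1CCCC(C)(C)[C@@H]2CC[C@@](C)([C@H](B3OC(C)(C)C(C)(C)O3)c3ccoc3)[C@H]12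
F8 | step 21 | 2-{2-(furan-3-yl)-2-[(1S,3aR,8aS)-1,4,4-trimethyl-8-methylidenedecahydroazulen-1-yl]ethyl}-4,4,5,5-tetramethyl-1,3,2-dioxaborolane | C=C1CCCC(C)(C)[C@@H]2CC[C@@](C)([C@H](CB3OC(C)(C)C(C)(C)O3)c3ccoc3)[C@H]12
F9 | step 21 | 2-(furan-3-yl)-2-[(1R,3aR,8aS)-1,4,4-trimethyl-8-methylidenedecahydroazulen-1-yl]ethan-1-ol | C=C1CCCC(C)(C)[C@@H]2CC[C@@](C)([C@H](CO)c3ccoc3)[C@H]12
F10 | step 21 | 2-(furan-3-yl)-2-[(1R,3aR,8aS)-1,4,4-trimethyl-8-methylidenedecahydroazulen-1-yl]ethyl acetate | C=C1CCCC(C)(C)[C@@H]2CC[C@@](C)([C@H](COC(C)=O)c3ccoc3)[C@H]12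
F11 | step 21 | 2-(2-hydroxy-5-oxo-2,5-dihydrofuran-3-yl)-2-[(1R,3aR,8aS)-1,4,4-trimethyl-8-methylidenedecahydroazulen-1-yl]ethyl acetate (hemiacetal epimers) | C=C1CCCC(C)(C)[C@@H]2CC[C@@](C)([C@H](COC(C)=O)C3=CC(=O)OC3O)[C@H]12
F12 | step 21 | 2-(5-oxo-2,5-dihydrofuran-3-yl)-2-[(1R,3aR,8aS)-1,4,4-trimethyl-8-methylidenedecahydroazulen-1-yl]ethyl acetate | C=C1CCCC(C)(C)[C@@H]2CC[C@@](C)([C@H](COC(C)=O)C3=CC(=O)OC3)[C@H]12
F13 | step 11 | (1R,3aR,8aS)-1,4-dimethyl-8-methylidene-4-[(phenylsulfanyl)methyl]-1-{[tri(propan-2-yl)silyloxy]methyl}octahydroazulen-5(1H)-one (C4 epimers) | C=C1CCC(=O)C(C)(CSc3ccccc3)[C@@H]2CC[C@@](C)(CO[Si](C(C)C)(C(C)C)C(C)C)[C@H]12
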